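**Retrosynthetic overview** (tetralin numbering: C1 carries the aryl group, C2/C3 the CH2OH groups, C4 is CH2, C6 OMe, C7/C8 OH)

1. Target 14 ⇐ tri-O-benzyl ether 13 by hydrogenolysis.
2. 13 ⇐ 1,7-diene 10: zirconocene diene bicyclization makes the C2–C3 bond, so the cyclohexane ring and a zirconacyclopentane close together; O2 then turns both C–Zr bonds into the two CH2OH groups.
3. 10 ⇐ catechol mono-cinnamyl ether 7: a chiral-boron-promoted aromatic Claisen shift makes the aryl–C1 bond ortho to O8 (regiochemistry fixed by the ether oxygen) and sets C1.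
4. 7 ⇐ 5-allyl-3-methoxycatechol 3 (from eugenol, whose allyl group becomes C4–C3–CH2OH) + cinnamyl bromide 6 (from O-benzylvanillin).
5. Ring order: both benzene rings are bought; the carbocycle and the temporary zirconacycle form in step 8, and the zirconacycle is opened in the same pot.

The route is written for the bromoborane enantiomer that gives the (S) centre at C1; the sense is checked in the first run.

**Step 1**
Reactants: 1 eugenol (4-allyl-2-methoxyphenol)
Product: 2 5-allyl-2-hydroxy-3-methoxybenzaldehyde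
Conditions: MgCl2 (1.5 equiv), Et3N (3.8 equiv), (CH2O)n (6 equiv), MeCN, reflux; 1 M HCl
Reagents that add atoms: paraformaldehyde (formaldehyde), C=O
Why: Casnati–Skattebøl magnesium-mediated ortho-formylation: the magnesium phenoxide delivers formaldehyde to the only free ortho carbon (the para carbon carries the allyl group) and a second formaldehyde oxidises the benzylic alkoxide by hydride transfer; no stereocentre.

**Step 2**
Reactants: 2 5-allyl-2-hydroxy-3-methoxybenzaldehyde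
Product: 3 5-allyl-3-methoxybenzene-1,2-diol
Conditions: 30% H2O2 (1.2 equiv), NaOH (1.0 equiv), H2O/THF, 0 °C → rt, N2; then 1 M HCl
Reagents that add atoms: hydrogen peroxide, OO
Why: Dakin oxidation: hydroperoxide adds to the ortho-hydroxy aldehyde, the aryl group migrates to oxygen and the formate is hydrolysed, the terminal alkene being inert to basic H2O2; no stereocentre.

**Step 3**
Reactants: 4 4-(benzyloxy)-3-methoxybenzaldehyde (O-benzylvanillin)
Product: 5 (±)-1-[4-(benzyloxy)-3-methoxyphenyl]prop-2-en-1-ol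
Conditions: CH2=CHMgBr (1.2 equiv), THF, 0 °C; then H2O
Reagents that add atoms: vinylmagnesium bromide, C=C[Mg]Br
Why: Grignard 1,2-addition to the aldehyde; the carbinol is racemic, which does not matter because the next step removes this stereocentre.

**Step 4**
Reactants: 5 (±)-1-[4-(benzyloxy)-3-methoxyphenyl]prop-2-en-1-ol
Product: 6 (E)-1-(benzyloxy)-4-(3-bromoprop-1-en-1-yl)-2-methoxybenzene
Conditions: PBr3 (0.35 equiv), Et2O, −10 → 0 °C; cold aq. NaHCO3 wash, used at once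
Reagents that add atoms: phosphorus tribromide, BrP(Br)Br
Why: Bromination with allylic transposition (SN2'/ion-pair return): the aryl vinyl carbinol gives the conjugated, thermodynamically favoured (E)-cinnamyl bromide; no stereocentre.

**Step 5**
Reactants: 3 5-allyl-3-methoxybenzene-1,2-diol; 6 (E)-1-(benzyloxy)-4-(3-bromoprop-1-en-1-yl)-2-methoxybenzene
Product: 7 4-allyl-2-{[(2E)-3-(4-benzyloxy-3-methoxyphenyl)prop-2-en-1-yl]oxy}-6-methoxyphenol
Conditions: K2CO3 (1.05 equiv), acetone, 0 °C → rt, N2; 6 (1.0 equiv) added slowly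
Reagents that add atoms: none
Why: Williamson ether synthesis (SN2 at the primary allylic carbon, E geometry kept): the mono-phenoxide reacts at the less hindered oxygen, the one flanked by a ring hydrogen, not at the oxygen flanked by OMe; no stereocentre.

**Step 6**
Reactants: 7 4-allyl-2-{[(2E)-3-(4-benzyloxy-3-methoxyphenyl)prop-2-en-1-yl]oxy}-6-methoxyphenol
Product: 9 4-allyl-3-[(1S)-1-(4-benzyloxy-3-methoxyphenyl)prop-2-en-1-yl]-6-methoxybenzene-1,2-diol, via aryloxyborane chelate 8 (not isolated)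
Conditions: the appropriate enantiomer of C2-symmetric TsNHCH(Ph)CH(Ph)NHTs (1.5 equiv) + BBr3 (1.5 equiv), CH2Cl2, rt, then evacuate; 7, Et3N (1.5 equiv), CH2Cl2, −78 → −45 °C, 48 h; MeOH, H2O (sulfonamide recovered)
Reagents that add atoms: none
Why: Enantioselective aromatic Claisen rearrangement ([3,3]) of a catechol mono-allyl ether promoted by a Corey-type chiral bromoborane: boron binds the free phenol and coordinates the ether oxygen in 8, so the shift runs at −45 °C to the only free ortho carbon of that oxygen (this fixes the aryl–C1 bond) and the C2-symmetric sulfonamide shields one face of the chair transition state, setting C1 as S.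

**Step 7**
Reactants: 9 4-allyl-3-[(1S)-1-(4-benzyloxy-3-methoxyphenyl)prop-2-en-1-yl]-6-methoxybenzene-1,2-diol
Product: 10 1-allyl-3,4-bis(benzyloxy)-2-[(1S)-1-(4-benzyloxy-3-methoxyphenyl)prop-2-en-1-yl]-5-methoxybenzene
Conditions: BnBr (2.5 equiv), K2CO3 (3 equiv), DMF, 40 °C
Reagents that add atoms: benzyl bromide, BrCc1ccccc1
Why: Williamson benzylation of both phenols, needed because acidic O–H would destroy the organozirconium reagent; C1 is not touched.

**Step 8**
Reactants: 10 1-allyl-3,4-bis(benzyloxy)-2-[(1S)-1-(4-benzyloxy-3-methoxyphenyl)prop-2-en-1-yl]-5-methoxybenzene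
Product: 13 [(1S,2R,3R)-7,8-bis(benzyloxy)-1-(4-benzyloxy-3-methoxyphenyl)-6-methoxy-1,2,3,4-tetrahydronaphthalene-2,3-diyl]dimethanol, via zirconacyclopentane 11 (not isolated), via zirconium dialkoxide 12 (not isolated)
Conditions: Cp2ZrCl2 (1.2 equiv), n-BuLi (2.4 equiv), THF, −78 °C, 1 h; 10, −78 °C → rt, 6 h, then 50 °C, 2 h; dry O2, −78 → 0 °C; 1 M HCl
Reagents that add atoms: dioxygen, O=O
Why: Negishi zirconocene diene bicyclization followed by Schwartz-type oxygenation: "Cp2Zr" couples the two terminal alkenes (new C2–C3 bond), closing the cyclohexane ring and the zirconacyclopentane 11 together; the coupling is reversible and equilibrates to the trans-fused ring with the CH2Zr arm on C2 trans to the C1 aryl group, which sets C2 (R) and C3 (R) from C1, and O2 then inserts into both C–Zr bonds with retention to give, after hydrolysis, the two CH2OH groups.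

**Step 9**
Reactants: 13 [(1S,2R,3R)-7,8-bis(benzyloxy)-1-(4-benzyloxy-3-methoxyphenyl)-6-methoxy-1,2,3,4-tetrahydronaphthalene-2,3-diyl]dimethanol
Product: 14 (6R,7R,8S)-8-(4-hydroxy-3-methoxyphenyl)-6,7-bis(hydroxymethyl)-3-methoxy-5,6,7,8-tetrahydronaphthalene-1,2-diol (target; 1S,2R,3R in tetralin numbering)
Conditions: H2 (1 atm), 10% Pd/C, EtOAc/MeOH, rt
Reagents that add atoms: none
Why: Catalytic hydrogenolysis of the three benzyl ethers; the C–C bonds at C1 and all three stereocentres are untouched and the product is 14.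

**Compound list**

1 | eugenol (4-allyl-2-methoxyphenol) | C=CCc1ccc(O)c(OC)c1 | starting material
2 | 5-allyl-2-hydroxy-3-methoxybenzaldehyde | O=Cc1cc(CC=C)cc(OC)c1O | intermediate
3 | 5-allyl-3-methoxybenzene-1,2-diol | C=CCc1cc(O)c(O)c(OC)c1 | intermediate
4 | 4-(benzyloxy)-3-methoxybenzaldehyde | O=Cc1ccc(OCc2ccccc2)c(OC)c1 | starting material
5 | (±)-1-[4-(benzyloxy)-3-methoxyphenyl]prop-2-en-1-ol | C=CC(O)c1ccc(OCc2ccccc2)c(OC)c1 | intermediate
6 | (E)-1-(benzyloxy)-4-(3-bromoprop-1-en-1-yl)-2-methoxybenzene | BrC/C=C/c1ccc(OCc2ccccc2)c(OC)c1 | intermediate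
7 | 4-allyl-2-{[(2E)-3-(4-benzyloxy-3-methoxyphenyl)prop-2-en-1-yl]oxy}-6-methoxyphenol | C=CCc1cc(OC/C=C/c2ccc(OCc3ccccc3)c(OC)c2)c(O)c(OC)c1 | intermediate
8 | aryloxyborane chelate: trans-4,5-diphenyl-1,3-bis(p-tolylsulfonyl)-1,3,2-diazaborolidin-2-yl ether of the phenol oxygen of 7 (hand of the diazaborolidine not drawn) | C=CCc1cc(OC/C=C/c2ccc(OCc3ccccc3)c(OC)c2)c(OB2N(S(=O)(=O)c3ccc(C)cc3)C(c3ccccc3)C(c3ccccc3)N2S(=O)(=O)c2ccc(C)cc2)c(OC)c1 | intermediate (not isolated)
9 | 4-allyl-3-[(1S)-1-(4-benzyloxy-3-methoxyphenyl)prop-2-en-1-yl]-6-methoxybenzene-1,2-diol | COc1cc([C@H](C=C)c2c(CC=C)cc(OC)c(O)c2O)ccc1OCc1ccccc1 | intermediate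
10 | 1-allyl-3,4-bis(benzyloxy)-2-[(1S)-1-(4-benzyloxy-3-methoxyphenyl)prop-2-en-1-yl]-5-methoxybenzene | COc1cc([C@H](C=C)c2c(CC=C)cc(OC)c(OCc3ccccc3)c2OCc2ccccc2)ccc1OCc1ccccc1 | intermediate
11 | zirconacyclopentane: Cp2Zr bridging the C2-CH2 and C3-CH2 carbons of the (1S,2R,3R)-7,8-bis(benzyloxy)-1-(4-benzyloxy-3-methoxyphenyl)-6-methoxytetralin core | COc1cc([C@H]2c3c(cc(OC)c(OCc4ccccc4)c3OCc3ccccc3)C[C@H]5C[Zr+2]C[C@H]25)ccc1OCc1ccccc1.c1cc[cH-]c1.c1cc[cH-]c1 | intermediate (not isolated)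
12 | zirconium dialkoxide: Cp2Zr bound to both CH2O oxygens of the same (1S,2R,3R) core | COc1cc([C@H]2c3c(cc(OC)c(OCc4ccccc4)c3OCc3ccccc3)C[C@H]5CO[Zr+2]OC[C@H]25)ccc1OCc1ccccc1.c1cc[cH-]c1.c1cc[cH-]c1 | intermediate (not isolated)
13 | [(1S,2R,3R)-7,8-bis(benzyloxy)-1-(4-benzyloxy-3-methoxyphenyl)-6-methoxy-1,2,3,4-tetrahydronaphthalene-2,3-diyl]dimethanol | COc1cc([C@H]2c3c(cc(OC)c(OCc4ccccc4)c3OCc3ccccc3)C[C@@H](CO)[C@@H]2CO)ccc1OCc1ccccc1 | intermediate
14 | (6R,7R,8S)-8-(4-hydroxy-3-methoxyphenyl)-6,7-bis(hydroxymethyl)-3-methoxy-5,6,7,8-tetrahydronaphthalene-1,2-diol | COc1cc([C@H]2c3c(cc(OC)c(O)c3O)C[C@@H](CO)[C@@H]2CO)ccc1O | target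

**Step count**

Total steps: 9. Longest linear sequence: 7 (1 → 2 → 3 → 7 → 9 → 10 → 13 → 14; the branch 4 → 5 → 6 → 7 → … is also 7).

**Three steps most likely to fail, with fallbacks**

Step 8 (zirconocene bicyclization and oxygenation). Risks: zirconium-induced migration of the doubly benzylic, allylic double bond into conjugation; incomplete equilibration to the trans,trans ring; a modest yield in the O2 step. The fallback sets out from 10 and comes back at 13. Double hydroboration of 10 (9-BBN; H2O2/NaOH) gives the seco-diol 3-{3,4-bis(benzyloxy)-2-[(1S)-1-(4-benzyloxy-3-methoxyphenyl)-3-hydroxypropyl]-5-methoxyphenyl}propan-1-ol F1. Oxidation (TEMPO/PhI(OAc)2, MeCN–H2O) gives the diacid (3S)-3-(4-benzyloxy-3-methoxyphenyl)-3-[2,3-bis(benzyloxy)-6-(2-carboxyethyl)-4-methoxyphenyl]propanoic acid F2, and TMSCHN2 gives its dimethyl ester F3. The bis-enolate of F3 (LDA, 2.2 equiv, THF, −78 °C) is closed by intramolecular oxidative enolate coupling (CuCl2 or I2), which forms the C2–C3 bond. NaOMe/MeOH then equilibrates the two ester-bearing centres against the fixed C1 to the all-trans diester dimethyl (1S,2R,3R)-7,8-bis(benzyloxy)-1-(4-benzyloxy-3-methoxyphenyl)-6-methoxy-1,2,3,4-tetrahydronaphthalene-2,3-dicarboxylate F4. LiAlH4 reduction of F4 gives 13.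

Step 6 (asymmetric aromatic Claisen). Risk: the p-alkoxycinnamyl ether may ionise on boron, giving the [1,3]-shifted product or low ee. The fallback sets out from 3 and comes back at 10. A second magnesium-mediated ortho-formylation of 3 gives 6-allyl-2,3-dihydroxy-4-methoxybenzaldehyde F5. Benzylation of its dianion (NaH 2 equiv, DMSO; BnBr 1 equiv) at the oxygen not hydrogen-bonded to the aldehyde gives 6-allyl-3-(benzyloxy)-2-hydroxy-4-methoxybenzaldehyde F6. Vinylmagnesium bromide gives the carbinol (±)-1-[6-allyl-3-(benzyloxy)-2-hydroxy-4-methoxyphenyl]prop-2-en-1-ol F7. F7 is converted in situ to its ortho-quinone methide; a 3,3'-dibromo-BINOL catalyst (enantiomer chosen for S) with diisopropyl (4-benzyloxy-3-methoxyphenyl)boronate then transfers the aryl group 1,4 through the boron-bound phenol oxygen. This gives 3-allyl-6-(benzyloxy)-2-[(1S)-1-(4-benzyloxy-3-methoxyphenyl)prop-2-en-1-yl]-5-methoxyphenol F8, and benzylation of F8 gives 10.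

Step 5 (mono-etherification of the catechol). Risk: alkylation at the other oxygen or at both; the wrong regioisomer cannot rearrange in step 6, but it costs material. The fallback sets out from 2 and comes back at 7, fixing the regiochemistry by the order of events. SEMCl/iPr2NEt on 2 gives 5-allyl-3-methoxy-2-{[2-(trimethylsilyl)ethoxy]methoxy}benzaldehyde F9. Baeyer–Villiger oxidation (mCPBA, NaHCO3, CH2Cl2, 0 °C; the electron-rich aldehyde reacts far faster than the terminal alkene) and formate hydrolysis (KOH/MeOH) give 5-allyl-3-methoxy-2-{[2-(trimethylsilyl)ethoxy]methoxy}phenol F10, whose only free OH is the one to be alkylated. Alkylation with 6 (K2CO3, acetone) gives 5-allyl-1-{[(2E)-3-(4-benzyloxy-3-methoxyphenyl)prop-2-en-1-yl]oxy}-3-methoxy-2-{[2-(trimethylsilyl)ethoxy]methoxy}benzene F11, and TBAF (THF, 60 °C) removes the SEM group to give 7.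

**Further compounds**

F1 | step 8 | 3-{3,4-bis(benzyloxy)-2-[(1S)-1-(4-benzyloxy-3-methoxyphenyl)-3-hydroxypropyl]-5-methoxyphenyl}propan-1-ol | COc1cc([C@H](CCO)c2c(CCCO)cc(OC)c(OCc3ccccc3)c2OCc2ccccc2)ccc1OCc1ccccc1
F2 | step 8 | (3S)-3-(4-benzyloxy-3-methoxyphenyl)-3-[2,3-bis(benzyloxy)-6-(2-carboxyethyl)-4-methoxyphenyl]propanoic acid | COc1cc([C@H](CC(=O)O)c2c(CCC(=O)O)cc(OC)c(OCc3ccccc3)c2OCc2ccccc2)ccc1OCc1ccccc1
F3 | step 8 | methyl (3S)-3-(4-benzyloxy-3-methoxyphenyl)-3-[2,3-bis(benzyloxy)-4-methoxy-6-(3-methoxy-3-oxopropyl)phenyl]propanoate | COc1cc([C@H](CC(=O)OC)c2c(CCC(=O)OC)cc(OC)c(OCc3ccccc3)c2OCc2ccccc2)ccc1OCc1ccccc1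
F4 | step 8 | dimethyl (1S,2R,3R)-7,8-bis(benzyloxy)-1-(4-benzyloxy-3-methoxyphenyl)-6-methoxy-1,2,3,4-tetrahydronaphthalene-2,3-dicarboxylate | COc1cc([C@H]2c3c(cc(OC)c(OCc4ccccc4)c3OCc3ccccc3)C[C@@H](C(=O)OC)[C@@H]2C(=O)OC)ccc1OCc1ccccc1
F5 | step 6 | 6-allyl-2,3-dihydroxy-4-methoxybenzaldehyde | O=Cc1c(CC=C)cc(OC)c(O)c1O
F6 | step 6 | 6-allyl-3-(benzyloxy)-2-hydroxy-4-methoxybenzaldehyde | O=Cc1c(CC=C)cc(OC)c(OCc2ccccc2)c1O
F7 | step 6 | (±)-1-[6-allyl-3-(benzyloxy)-2-hydroxy-4-methoxyphenyl]prop-2-en-1-ol | C=CC(O)c1c(CC=C)cc(OC)c(OCc2ccccc2)c1O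
F8 | step 6 | 3-allyl-6-(benzyloxy)-2-[(1S)-1-(4-benzyloxy-3-methoxyphenyl)prop-2-en-1-yl]-5-methoxyphenol | COc1cc([C@H](C=C)c2c(CC=C)cc(OC)c(OCc3ccccc3)c2O)ccc1OCc1ccccc1
F9 | step 5 | 5-allyl-3-methoxy-2-{[2-(trimethylsilyl)ethoxy]methoxy}benzaldehyde | O=Cc1cc(CC=C)cc(OC)c1OCOCC[Si](C)(C)C
F10 | step 5 | 5-allyl-3-methoxy-2-{[2-(trimethylsilyl)ethoxy]methoxy}phenol | Oc1cc(CC=C)cc(OC)c1OCOCC[Si](C)(C)C
F11 | step 5 | 5-allyl-1-{[(2E)-3-(4-benzyloxy-3-methoxyphenyl)prop-2-en-1-yl]oxy}-3-methoxy-2-{[2-(trimethylsilyl)ethoxy]methoxy}benzene | C=CCc1cc(OC/C=C/c2ccc(OCc3ccccc3)c(OC)c2)c(OCOCC[Si](C)(C)C)c(OC)c1
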